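# Proposed synthesis of CNP0128506.1

## Analysis of the target

The target is a flavan: chroman rings A and C are fused, ring B is a catechol on C2, and the C3 oxygen carries a 4-hydroxy-3,5-dimethoxybenzoyl (syringoyl) group. There are two adjacent stereocentres, C2 (R) and C3 (R), and they are cis: the ring-B aryl group and the acyloxy group lie on the same face of ring C, the less stable of the two arrangements. Five phenols are free; ring A is a phloroglucinol-type ring that is nucleophilic at C6 and C8 and easily oxidised, ring B is an oxidisable catechol, and C2 is a benzylic ether carbon that can epimerise in base or on heating. The two aryl methyl ethers and the hindered secondary ester must survive the release of the five phenols, which points to benzyl ethers removed by hydrogenolysis. The difficulty lies in the 2,3-cis relative and (2R,3R) absolute configuration, in the fact that C4 is a plain CH2 (any route through a C4 carbonyl pays for its removal), and in the low tolerance of the electron-rich ring A for strong acid or oxidants. The plan rests on one feature of ring A: O1 is bound to C8a, C4 is bound to C4a, these two carbons are neighbours, and the C5 oxygen sits beside C4a. This is the pattern left when a 3,5-dioxygenated benzyne takes up the oxygen and the carbon of one aldehyde group, so ring A can arrive as an aryne and O1, C2, C3 and C4 as an α-oxygenated cinnamaldehyde.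

## Retrosynthetic reasoning

The five O–benzyl bonds of the penta-benzyl ester 22 are the last to be cut, giving target 23. All phenols are carried as benzyl ethers from the starting materials, because hydrogenolysis is the one deprotection that leaves the aryl methyl ethers, the ester and both stereocentres alone, and because the free polyphenol should exist only at the very end.

The acyl C–O3 bond of 22 is cut next, giving the (2R,3R) alcohol 18 and the protected acid 21. This divides the molecule into a flavan-3-ol and a simple benzoic acid, and acylation on oxygen cannot disturb C3. Acid 21 goes back to syringic acid 19 by benzylation through ester 20.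

Alcohol 18 is traced to the racemic ketone 17 by cutting the C3–H bond. With a carbonyl at C3, the C2 hydrogen is α to a ketone, benzylic and α to oxygen, so the two enantiomers of 17 interconvert. A chiral hydride donor that reduces one of them faster, from the face opposite to the aryl group, then sets C2 and C3 together. The forward step must be cis-selective and enantioselective, with racemisation faster than reduction.

Ketone 17 is the hydrolysis product of the methyl enol ether 16. The enol ether is the form in which the C3 oxygen survives ring construction; hydrolysis turns C4 into CH2 by protonation, so no oxygen ever has to be removed from C4.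

Chromene 16 is cut at three bonds, O1–C8a, C4–C4a and O1–C2, giving silyl triflate 8 and enal 12. Forward, 8 releases aryne 13, which adds across the C=O of 12 to give benzoxete 14; this opens to o-quinone methide 15, which closes ring C. The cut is made here because it joins two halves of similar size, uses a ring A whose oxygenation is bought, and delivers C3 at the ketone oxidation level. The forward reaction must place the oxygen on the aryne carbon remote from the flanking benzyloxy group.

Triflate 8 is cut at the O–S and C–Si bonds. It goes back through the ortho-silyl carbamate 6 and carbamate 2 to phenol 1; the carbamate directs metalation to the position between itself and a benzyloxy group (intermediates 3, 4 and 5), and its removal gives phenol 7 for triflation.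

Enal 12 is cut at its C=C bond, giving aldehyde 10 and aldehyde 11 by an aldol condensation; 11 is released from its acetal 9.

## Alternatives that were turned down

Alternative 1: Ring A itself is taken apart. The C4a–C5 bond is cut and the ring unfolds to the open-chain triketo ester A2, which carries ring B at its cinnamoyl end. Forward, methoxide would fold A2 by an intramolecular Claisen condensation (C6 carbanion onto the C1 ester) and aromatisation would give the trihydroxychalcone A1. In its favour, all three ring-A oxygens come from chain carbonyls, so no regiochemical question arises on ring A, and neither an organolithium reagent nor an aryne is needed; on these two points it is at least as strong as the chosen plan. Against it, A1 has the wrong oxidation pattern on ring C (a carbonyl at C4, nothing at C3). After ring closure the C3 oxygen must be brought in, the C4 oxygen removed and both stereocentres set in separate operations. The folding also competes with aldol-type closure of the same polyketone and with pyrone formation, and the three ring-A phenols emerge free and must be differentiated again. Ring A is also the cheapest part of the molecule to buy. The chosen strategy offers instead a bought, protected ring A and a ring-C closure that leaves C3 at the ketone level and C4 without oxygen, which saves several steps.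

Alternative 2: The cut is across ring C at C4–C3 and O1–C2. Forward, a chiral phosphoric acid would dehydrate salicyl alcohol A4 to o-quinone methide A5, which would add the Z-enol ester A6 in a [4+2] cycloaddition to give A3, the same compound as 22 here. This is the most convergent plan: ring C, both stereocentres and the ester arrive in one step and only hydrogenolysis remains, so on step count and convergence it is clearly stronger than the chosen strategy. Against it, three selectivities rest on one step with poorly matched partners:
- The regiochemistry needs the methide carbon to bond to the acyloxy-bearing alkene carbon, against the polarisation imposed by the enol oxygen, and relies on the electron-rich aryl group winning.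
- The cis relationship survives only if the addition is concerted and A6 neither isomerises nor hydrolyses under the acid that generates A5.
- The catalyst must differentiate the faces of a dienophile that offers it no hydrogen-bond donor.

A6 is also an acid-labile enol ester of an electron-rich arylacetaldehyde and must be made as the pure Z isomer. The chosen strategy is longer but separates these decisions, each settled by one element: regiochemistry by aryne polarisation, the cis relationship by hydride approach opposite to the aryl group, and absolute configuration by the reduction catalyst.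

Alternative 3: The C3=C4 bond is cut. Forward, the second-generation Grubbs catalyst (H2IMes)(PCy3)Cl2Ru=CHPh would close diene A8, an enantiopure 1-arylallyl aryl ether with an ortho vinyl group, to the (S)-2H-chromene A7. In its favour, ring-closing metathesis to 2H-chromenes is dependable, and C2 is fixed before ring closure by an independent asymmetric etherification; on predictability of the absolute configuration it is stronger than a dynamic kinetic resolution. Against it, A7 has no oxygen at C3. Hydroboration–oxidation would add it anti to the aryl group, giving the 2,3-trans relationship, so an oxidation–reduction or an inversion at C3 must follow. The C2 centre of A7 is allylic, benzylic and oxygen-bound and can racemise by reversible electrocyclic ring opening or acid ionisation. A8 also needs a ring-A phenol with an ortho vinyl group, which takes several steps. The chosen strategy carries the C3 oxygen from the start, needs no inversion, and makes C2 racemic on purpose so that its lability is used and not feared.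

Key step: step 5

Remark on the chemistry (assumption): in step 7 the unbranched benzylic C4 side of ketone 17 is taken to lie next to the arene ligand of the catalyst and the branched C2 side away from it; on this model the catalyst tells the two sides apart, so its hand decides which face of C3 receives the hydride, and the catalyst enantiomer that gives the (3R) carbinol is assigned by a test reaction.

## Route

Step 1
Reactants: 1 3,5-bis(benzyloxy)phenol
Product: 2 3,5-bis(benzyloxy)phenyl N-isopropylcarbamate
Conditions: i-PrNCO, Et3N (cat.), CH2Cl2, rt
Reagents that add atoms: isopropyl isocyanate, CC(C)N=C=O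
Why: Carbamoylation of the phenol by addition of O–H across the isocyanate; the secondary carbamate is a strong director for metalation and can later be removed under mild amine conditions.

Step 2
Reactants: 2 3,5-bis(benzyloxy)phenyl N-isopropylcarbamate
Product: 6 3,5-bis(benzyloxy)-2-(trimethylsilyl)phenyl N-isopropylcarbamate, via N-silyl carbamate 3 (not isolated), via aryllithium 4 (not isolated), via bis-silyl carbamate 5 (not isolated)
Conditions: t-BuMe2SiOTf, TMEDA, Et2O, 0 °C → rt; n-BuLi, TMEDA, −78 °C; Me3SiCl, −78 °C → rt; aq. NaHSO4
Reagents that add atoms: chlorotrimethylsilane, C[Si](C)(C)Cl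
Why: Directed ortho-metalation: after temporary N-silylation the carbamate is the strongest directing group on the ring, and n-BuLi/TMEDA removes the proton between it and a benzyloxy group (both such positions are equivalent by symmetry). Me3SiCl traps the aryllithium at −78 °C before an anionic Fries shift, and the N-silyl group is lost on acidic work-up.

Step 3
Reactants: 6 3,5-bis(benzyloxy)-2-(trimethylsilyl)phenyl N-isopropylcarbamate
Product: 8 3,5-bis(benzyloxy)-2-(trimethylsilyl)phenyl trifluoromethanesulfonate, via silyl phenol 7 (not isolated)
Conditions: DBU, Et2NH, MeCN, 40 °C; then PhNTf2, rt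
Reagents that add atoms: N-phenylbis(trifluoromethanesulfonimide), O=S(=O)(N(c1ccccc1)S(=O)(=O)C(F)(F)F)C(F)(F)F
Why: One-pot carbamate cleavage and triflation: DBU removes the N–H proton, the isocyanate is expelled (E1cB) and trapped by Et2NH, and the hindered phenoxide of 7 is triflated by PhNTf2. These mild conditions should leave the C–Si bond and the benzyl ethers untouched.

Step 4
Reactants: 9 1,1,2-trimethoxyethane; 10 3,4-bis(benzyloxy)benzaldehyde
Product: 12 (Z)-3-[3,4-bis(benzyloxy)phenyl]-2-methoxyprop-2-enal, via methoxyacetaldehyde 11 (not isolated)
Conditions: 9, sulfonic acid resin (Amberlyst 15, H+ form), H2O, 50 °C, filter; then slow addition of the solution (excess) to 10, NaOH (0.3 equiv), MeOH/THF/H2O, 0 °C → rt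
Reagents that add atoms: water, O
Why: Acetal hydrolysis followed by a crossed aldol (Claisen–Schmidt) condensation: 10 cannot enolise and 11 enolises only at the methoxy-bearing carbon. E1cB dehydration should give the more stable enal with the aryl group trans to the formyl group, which is the (Z) isomer by the sequence rules.

Step 5
Reactants: 8 3,5-bis(benzyloxy)-2-(trimethylsilyl)phenyl trifluoromethanesulfonate; 12 (Z)-3-[3,4-bis(benzyloxy)phenyl]-2-methoxyprop-2-enal
Product: 16 racemic 5,7-bis(benzyloxy)-2-[3,4-bis(benzyloxy)phenyl]-3-methoxy-2H-chromene, via aryne 13 (not isolated), via benzoxete 14 (not isolated), via o-quinone methide 15 (not isolated)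
Conditions: 12 (1.5 equiv), CsF, MeCN/THF, rt → 50 °C, slow addition of 8, argon
Reagents that add atoms: none
Why: Fluoride attacks silicon in 8 and triflate leaves, which releases aryne 13 at a low stationary concentration. The aldehyde oxygen of 12 adds to the aryne carbon remote from the flanking benzyloxy group, because that substituent distorts the triple bond and inductively stabilises the aryl anion developing next to it; the anion then closes on the carbonyl carbon, so the formal [2+2] addition gives benzoxete 14 with O1–C8a and C4–C4a in place. Thermal 4π ring opening of the strained four-membered ring gives o-quinone methide 15, and the isomer with the alkenyl group syn to the carbonyl oxygen closes ring C by a disrotatory oxa-6π electrocyclisation that forms O1–C2 and restores the aromaticity of ring A. The closest known reaction type is the fluoride-induced reaction of arynes with cinnamaldehydes and other α,β-unsaturated aldehydes to give 2H-chromenes. C2 is the only new stereocentre and should form racemic, since nothing chiral is present; this is intended, because the centre is corrected in step 7. The selectivity needed is regiochemical (5,7- and not 6,8-dioxygenation) and is secured by the benzyloxy group beside the triple bond; the aryl group of 12 is trans to the formyl carbon, so it points outwards in the ring closure and should not slow it. Enal 12 is used in excess so that the electron-rich enol ether of 16 does not compete for a second aryne.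

Step 6
Reactants: 16 racemic 5,7-bis(benzyloxy)-2-[3,4-bis(benzyloxy)phenyl]-3-methoxy-2H-chromene
Product: 17 racemic 5,7-bis(benzyloxy)-2-[3,4-bis(benzyloxy)phenyl]chroman-3-one
Conditions: 1 M HCl (aq), THF, rt, argon
Reagents that add atoms: water, O
Why: Enol ether hydrolysis: protonation at C4 gives the C3 oxocarbenium ion, water adds and methanol leaves, so C3 becomes the ketone and C4 a CH2 group. C2 stays racemic, which the next step requires.

Step 7
Reactants: 17 racemic 5,7-bis(benzyloxy)-2-[3,4-bis(benzyloxy)phenyl]chroman-3-one
Product: 18 (2R,3R)-5,7-bis(benzyloxy)-2-[3,4-bis(benzyloxy)phenyl]chroman-3-ol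
Conditions: RuCl(p-cymene)(TsDPEN) (2 mol%, enantiomer matched to the required 2R,3R configuration of 18), HCO2H/Et3N (1:1), DMF, 40 °C
Reagents that add atoms: none
Why: Noyori asymmetric transfer hydrogenation under dynamic kinetic resolution: C2–H of 17 is α to the ketone, benzylic and α to oxygen, so the enantiomers should interconvert through the enol in the amine/formate medium, while the product cannot. Hydride goes to the face of C3 opposite to the C2 aryl group, which gives the cis alcohol, and the catalyst is expected to reduce the (2R) ketone on the Si face of C3 faster than it reduces the (2S) ketone on either face, so C2 (R) and C3 (R) are set together under catalyst control.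

Step 8
Reactants: 19 syringic acid (4-hydroxy-3,5-dimethoxybenzoic acid)
Product: 21 4-(benzyloxy)-3,5-dimethoxybenzoic acid, via benzyl ester 20 (not isolated)
Conditions: BnBr, K2CO3, DMF, 60 °C; then NaOH, H2O/MeOH, reflux; HCl (aq) to pH 2
Reagents that add atoms: benzyl bromide, BrCc1ccccc1; sodium hydroxide, [Na+].[OH-]
Why: Williamson alkylation of phenoxide and carboxylate, then saponification of the benzyl ester only, the aryl benzyl ether being inert to hydroxide. The benzyl ether keeps the 4-hydroxyl from acylating in step 9 and leaves with the others in step 10.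

Step 9
Reactants: 18 (2R,3R)-5,7-bis(benzyloxy)-2-[3,4-bis(benzyloxy)phenyl]chroman-3-ol; 21 4-(benzyloxy)-3,5-dimethoxybenzoic acid
Product: 22 (2R,3R)-5,7-bis(benzyloxy)-2-[3,4-bis(benzyloxy)phenyl]chroman-3-yl 4-(benzyloxy)-3,5-dimethoxybenzoate
Conditions: DCC, DMAP (cat.), CH2Cl2, 0 °C → rt
Reagents that add atoms: none
Why: Steglich esterification (carbodiimide activation, acyl transfer through the acylpyridinium ion); acylation takes place on oxygen, so C3 is retained, and the neutral conditions should not endanger C2.

Step 10
Reactants: 22 (2R,3R)-5,7-bis(benzyloxy)-2-[3,4-bis(benzyloxy)phenyl]chroman-3-yl 4-(benzyloxy)-3,5-dimethoxybenzoate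
Product: 23 (2R,3R)-2-(3,4-dihydroxyphenyl)-5,7-dihydroxychroman-3-yl 4-hydroxy-3,5-dimethoxybenzoate (target)
Conditions: H2 (1 atm), Pd(OH)2/C, THF/MeOH, rt
Reagents that add atoms: none
Why: Hydrogenolysis of the five benzyl ethers under neutral conditions should leave the ester, the aryl methyl ethers and both stereocentres untouched; low pressure and room temperature protect the benzylic C2–O1 bond.

## Compound list

1 | 3,5-bis(benzyloxy)phenol | Oc1cc(OCc2ccccc2)cc(OCc2ccccc2)c1 | starting material
2 | 3,5-bis(benzyloxy)phenyl N-isopropylcarbamate | CC(C)NC(=O)Oc1cc(OCc2ccccc2)cc(OCc2ccccc2)c1 | intermediate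
3 | 3,5-bis(benzyloxy)phenyl N-(tert-butyldimethylsilyl)-N-isopropylcarbamate (N-silyl carbamate, not isolated) | CC(C)N(C(=O)Oc1cc(OCc2ccccc2)cc(OCc2ccccc2)c1)[Si](C)(C)C(C)(C)C | intermediate
4 | 2-lithio derivative of 3, lithium at the ring carbon between the carbamate oxygen and a benzyloxy group (aryllithium, not isolated) | [Li]c1c(OCc2ccccc2)cc(OCc2ccccc2)cc1OC(=O)N(C(C)C)[Si](C)(C)C(C)(C)C | intermediate
5 | 3,5-bis(benzyloxy)-2-(trimethylsilyl)phenyl N-(tert-butyldimethylsilyl)-N-isopropylcarbamate (bis-silyl carbamate, not isolated) | CC(C)N(C(=O)Oc1cc(OCc2ccccc2)cc(OCc2ccccc2)c1[Si](C)(C)C)[Si](C)(C)C(C)(C)C | intermediate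
6 | 3,5-bis(benzyloxy)-2-(trimethylsilyl)phenyl N-isopropylcarbamate | CC(C)NC(=O)Oc1cc(OCc2ccccc2)cc(OCc2ccccc2)c1[Si](C)(C)C | intermediate
7 | 3,5-bis(benzyloxy)-2-(trimethylsilyl)phenol (silyl phenol, present as its DBU salt, not isolated) | C[Si](C)(C)c1c(O)cc(OCc2ccccc2)cc1OCc1ccccc1 | intermediate
8 | 3,5-bis(benzyloxy)-2-(trimethylsilyl)phenyl trifluoromethanesulfonate | C[Si](C)(C)c1c(OCc2ccccc2)cc(OCc2ccccc2)cc1OS(=O)(=O)C(F)(F)F | intermediate
9 | 1,1,2-trimethoxyethane | COCC(OC)OC | starting material
10 | 3,4-bis(benzyloxy)benzaldehyde | O=Cc1ccc(OCc2ccccc2)c(OCc2ccccc2)c1 | starting material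
11 | methoxyacetaldehyde (aqueous solution, not isolated) | COCC=O | intermediate
12 | (Z)-3-[3,4-bis(benzyloxy)phenyl]-2-methoxyprop-2-enal | CO/C(C=O)=C\c1ccc(OCc2ccccc2)c(OCc2ccccc2)c1 | intermediate
13 | 3,5-bis(benzyloxy)benzyne (aryne, not isolated) | C1#CC(OCc2ccccc2)=CC(OCc2ccccc2)=C1 | intermediate
14 | racemic 3,5-bis(benzyloxy)-2-{(Z)-2-[3,4-bis(benzyloxy)phenyl]-1-methoxyethenyl}-2H-benzo[b]oxete (benzoxete, not isolated) | CO/C(=C\c1ccc(OCc2ccccc2)c(OCc2ccccc2)c1)C1Oc2cc(OCc3ccccc3)cc(OCc3ccccc3)c21 | intermediate
15 | (6Z)-3,5-bis(benzyloxy)-6-{(2Z)-3-[3,4-bis(benzyloxy)phenyl]-2-methoxyprop-2-en-1-ylidene}cyclohexa-2,4-dien-1-one (o-quinone methide, not isolated) | CO/C(/C=C1\C(=O)C=C(OCc2ccccc2)C=C1OCc1ccccc1)=C\c1ccc(OCc2ccccc2)c(OCc2ccccc2)c1 | intermediate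
16 | racemic 5,7-bis(benzyloxy)-2-[3,4-bis(benzyloxy)phenyl]-3-methoxy-2H-chromene | COC1=Cc2c(OCc3ccccc3)cc(OCc3ccccc3)cc2OC1c1ccc(OCc2ccccc2)c(OCc2ccccc2)c1 | intermediate
17 | racemic 5,7-bis(benzyloxy)-2-[3,4-bis(benzyloxy)phenyl]chroman-3-one | O=C1Cc2c(OCc3ccccc3)cc(OCc3ccccc3)cc2OC1c1ccc(OCc2ccccc2)c(OCc2ccccc2)c1 | intermediate
18 | (2R,3R)-5,7-bis(benzyloxy)-2-[3,4-bis(benzyloxy)phenyl]chroman-3-ol | O[C@@H]1Cc2c(OCc3ccccc3)cc(OCc3ccccc3)cc2O[C@@H]1c1ccc(OCc2ccccc2)c(OCc2ccccc2)c1 | intermediate
19 | syringic acid (4-hydroxy-3,5-dimethoxybenzoic acid) | COc1cc(C(=O)O)cc(OC)c1O | starting material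
20 | benzyl 4-(benzyloxy)-3,5-dimethoxybenzoate (benzyl ester, not isolated) | COc1cc(C(=O)OCc2ccccc2)cc(OC)c1OCc1ccccc1 | intermediate
21 | 4-(benzyloxy)-3,5-dimethoxybenzoic acid | COc1cc(C(=O)O)cc(OC)c1OCc1ccccc1 | intermediate
22 | (2R,3R)-5,7-bis(benzyloxy)-2-[3,4-bis(benzyloxy)phenyl]chroman-3-yl 4-(benzyloxy)-3,5-dimethoxybenzoate | COc1cc(C(=O)O[C@@H]2Cc3c(OCc4ccccc4)cc(OCc4ccccc4)cc3O[C@@H]2c2ccc(OCc3ccccc3)c(OCc3ccccc3)c2)cc(OC)c1OCc1ccccc1 | intermediate
23 | (2R,3R)-2-(3,4-dihydroxyphenyl)-5,7-dihydroxychroman-3-yl 4-hydroxy-3,5-dimethoxybenzoate | COc1cc(C(=O)O[C@@H]2Cc3c(O)cc(O)cc3O[C@@H]2c2ccc(O)c(O)c2)cc(OC)c1O | target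

## Step count and least certain steps

Total step count: 10. Longest linear sequence: 8 steps (steps 1, 2, 3, 5, 6, 7, 9 and 10, from 1 to 23).

**Step 5 (key step).** The most likely failure is slow capture of the aryne by the weakly nucleophilic carbonyl oxygen, so that aryne self-reaction takes over. A second aryne may also add to the o-quinone methide before it electrocyclises, or to the electron-rich enol ether of the product. The fallback abandons the aryne and reaches the same o-quinone methide from the phenol. From 1 and 12, PhB(OH)2 and AcOH (cat.) in toluene at reflux with removal of water should alkylate the phenol at its ortho carbon within a borate and give 5,7-bis(benzyloxy)-4-{(Z)-2-[3,4-bis(benzyloxy)phenyl]-1-methoxyethenyl}-2-phenyl-4H-1,3,2-benzodioxaborinine F1. On further heating F1 should lose the boron unit to give 15, which closes to 16. The fallback sets out from 1 and 12 and rejoins the route at 16; steps 1 to 3 are then not needed.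

**Step 7.** The carbonyl carbon of 17 carries no aryl group, so both flanks are sp3 benzylic carbons and the catalyst must read the C2 centre. Poor discrimination between the two ketone enantiomers and racemisation that is too slow relative to reduction are both possible. The fallback replaces asymmetric catalysis by resolution:
- From 17, LiBH(s-Bu)3 in THF at −78 °C should deliver hydride opposite to the aryl group and give racemic cis-5,7-bis(benzyloxy)-2-[3,4-bis(benzyloxy)phenyl]chroman-3-ol F2.
- Esterification with (S)-2-methoxy-2-phenylacetic acid (DCC, DMAP, CH2Cl2) should give two diastereomers, (2R,3R)-5,7-bis(benzyloxy)-2-[3,4-bis(benzyloxy)phenyl]chroman-3-yl (S)-2-methoxy-2-phenylacetate F3 and its (2S,3S) diastereomer F4, to be separated by chromatography or crystallisation.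
- Saponification of F3 (LiOH, THF/H2O) returns to the route at 18; F4 is set aside.

**Step 2.** Deprotonation at a benzylic O–CH2 position followed by a [1,2]-Wittig rearrangement, or lithiation between the two benzyloxy groups, may compete with the intended ortho-metalation. The fallback replaces deprotonation by halogen–lithium exchange:
- From 1, ortho-selective bromination (NBS, i-Pr2NH (cat.), CH2Cl2, 0 °C) should give 2-bromo-3,5-bis(benzyloxy)phenol F5.
- Silylation with (Me3Si)2NH in THF at reflux gives [2-bromo-3,5-bis(benzyloxy)phenoxy]trimethylsilane F6.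
- n-BuLi in THF at −100 °C exchanges bromine faster than any proton is removed, the silyl group shifts from oxygen to carbon (retro-Brook rearrangement) to give the lithium salt of 7, and Tf2O closes the sequence at 8.

**Step 4.** Self-condensation of the enolisable aldehyde 11 may outrun its crossed reaction with the electron-rich, poorly electrophilic 10, and the alkene geometry may not be uniform. The fallback builds the enal by olefination and redox adjustment:
- From 10, a Horner–Wadsworth–Emmons reaction with methyl 2-(dimethoxyphosphoryl)-2-methoxyacetate (NaH, THF) should give methyl (Z)-3-[3,4-bis(benzyloxy)phenyl]-2-methoxyprop-2-enoate F7.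
- i-Bu2AlH in CH2Cl2 at −78 °C reduces it to (Z)-3-[3,4-bis(benzyloxy)phenyl]-2-methoxyprop-2-en-1-ol F8.
- MnO2 in CH2Cl2 oxidises the allylic alcohol and returns to the route at 12.

## Further compounds

F1 | step 5 | 5,7-bis(benzyloxy)-4-{(Z)-2-[3,4-bis(benzyloxy)phenyl]-1-methoxyethenyl}-2-phenyl-4H-1,3,2-benzodioxaborinine (racemic) | CO/C(=C\c1ccc(OCc2ccccc2)c(OCc2ccccc2)c1)C1OB(c2ccccc2)Oc2cc(OCc3ccccc3)cc(OCc3ccccc3)c21
F2 | step 7 | racemic cis-5,7-bis(benzyloxy)-2-[3,4-bis(benzyloxy)phenyl]chroman-3-ol (relative configuration 2R*,3R*; one enantiomer drawn) | O[C@@H]1Cc2c(OCc3ccccc3)cc(OCc3ccccc3)cc2O[C@@H]1c1ccc(OCc2ccccc2)c(OCc2ccccc2)c1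
F3 | step 7 | (2R,3R)-5,7-bis(benzyloxy)-2-[3,4-bis(benzyloxy)phenyl]chroman-3-yl (S)-2-methoxy-2-phenylacetate | CO[C@H](C(=O)O[C@@H]1Cc2c(OCc3ccccc3)cc(OCc3ccccc3)cc2O[C@@H]1c1ccc(OCc2ccccc2)c(OCc2ccccc2)c1)c1ccccc1
F4 | step 7 | (2S,3S)-5,7-bis(benzyloxy)-2-[3,4-bis(benzyloxy)phenyl]chroman-3-yl (S)-2-methoxy-2-phenylacetate | CO[C@H](C(=O)O[C@H]1Cc2c(OCc3ccccc3)cc(OCc3ccccc3)cc2O[C@H]1c1ccc(OCc2ccccc2)c(OCc2ccccc2)c1)c1ccccc1
F5 | step 2 | 2-bromo-3,5-bis(benzyloxy)phenol | Oc1cc(OCc2ccccc2)cc(OCc2ccccc2)c1Br
F6 | step 2 | [2-bromo-3,5-bis(benzyloxy)phenoxy]trimethylsilane | C[Si](C)(C)Oc1cc(OCc2ccccc2)cc(OCc2ccccc2)c1Br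
F7 | step 4 | methyl (Z)-3-[3,4-bis(benzyloxy)phenyl]-2-methoxyprop-2-enoate | CO/C(C(=O)OC)=C\c1ccc(OCc2ccccc2)c(OCc2ccccc2)c1
F8 | step 4 | (Z)-3-[3,4-bis(benzyloxy)phenyl]-2-methoxyprop-2-en-1-ol | CO/C(CO)=C\c1ccc(OCc2ccccc2)c(OCc2ccccc2)c1
A1 | alternative 1 | (E)-3-[3,4-bis(benzyloxy)phenyl]-1-(2,4,6-trihydroxyphenyl)prop-2-en-1-one | O=C(/C=C/c1ccc(OCc2ccccc2)c(OCc2ccccc2)c1)c1c(O)cc(O)cc1O
A2 | alternative 1 | methyl (E)-9-[3,4-bis(benzyloxy)phenyl]-3,5,7-trioxonon-8-enoate | COC(=O)CC(=O)CC(=O)CC(=O)/C=C/c1ccc(OCc2ccccc2)c(OCc2ccccc2)c1
A3 | alternative 2 | (2R,3R)-5,7-bis(benzyloxy)-2-[3,4-bis(benzyloxy)phenyl]chroman-3-yl 4-(benzyloxy)-3,5-dimethoxybenzoate (identical with 22) | COc1cc(C(=O)O[C@@H]2Cc3c(OCc4ccccc4)cc(OCc4ccccc4)cc3O[C@@H]2c2ccc(OCc3ccccc3)c(OCc3ccccc3)c2)cc(OC)c1OCc1ccccc1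
A4 | alternative 2 | 3,5-bis(benzyloxy)-2-(hydroxymethyl)phenol | OCc1c(O)cc(OCc2ccccc2)cc1OCc1ccccc1
A5 | alternative 2 | 3,5-bis(benzyloxy)-6-methylidenecyclohexa-2,4-dien-1-one | C=C1C(=O)C=C(OCc2ccccc2)C=C1OCc1ccccc1
A6 | alternative 2 | (Z)-2-[3,4-bis(benzyloxy)phenyl]ethenyl 4-(benzyloxy)-3,5-dimethoxybenzoate | COc1cc(C(=O)O/C=C\c2ccc(OCc3ccccc3)c(OCc3ccccc3)c2)cc(OC)c1OCc1ccccc1
A7 | alternative 3 | (S)-5,7-bis(benzyloxy)-2-[3,4-bis(benzyloxy)phenyl]-2H-chromene | C1=C[C@@H](c2ccc(OCc3ccccc3)c(OCc3ccccc3)c2)Oc2cc(OCc3ccccc3)cc(OCc3ccccc3)c21
A8 | alternative 3 | 3,5-bis(benzyloxy)-2-ethenyl-1-{[(1S)-1-(3,4-bis(benzyloxy)phenyl)prop-2-en-1-yl]oxy}benzene | C=C[C@@H](c1ccc(OCc2ccccc2)c(OCc2ccccc2)c1)Oc1cc(OCc2ccccc2)cc(OCc2ccccc2)c1C=C
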